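All runs come from a simulation for an exercise.

**Noon against summer.** You wanted a quick number, so I started from the noon and summer runs, which differed in free catalyst loading. Product at 6.00 min rose from 3.4% to 5.7%, which I read as a catalyst order of 1.38, a loose reading given the scatter.

all flasks: added ligand 12 mM
- noon: starting material 0.40 M; partner 0.80 equiv; free catalyst 1.1 mol%; run made earlier
- summer: starting material 0.40 M; partner 0.80 equiv; free catalyst 1.6 mol%; run made earlier
- midnight: starting material 0.60 M; partner 0.80 equiv; free catalyst 2.1 mol%; run made earlier
- flask: starting material 0.40 M; partner 0.800 equiv; free catalyst 2.1 mol%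

| run | time / min | product / % | starting material / % |
|---|---|---|---|
| noon | 0.833 | 0.2 | 99.4 |
| noon | 2.00 | 2.1 | 99.2 |
| noon | 4.00 | 2.0 | 97.7 |
| noon | 6.00 | 3.4 | 96.3 |
| summer | 0.500 | 0 | 100.0 |
| summer | 1.00 | 1.5 | 98.7 |
| summer | 2.50 | 1.9 | 97.6 |
| summer | 6.00 | 5.7 | 94.4 |
| midnight | 0.500 | 1.3 | 99.5 |
| midnight | 1.00 | 3.0 | 97.4 |
| midnight | 2.50 | 5.6 | 93.9 |
| midnight | 6.00 | 15.1 | 85.0 |

(standard deviation of a reading: 0.5 percentage points)

- steps thought possible: free catalyst + added ligand <-> idle complex; catalyst intermediate C -> free catalyst + product; partner + catalyst intermediate B -> catalyst intermediate C; starting material + free catalyst -> catalyst intermediate A; catalyst intermediate A -> catalyst intermediate B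

- apparent order in partner when 20% of the starting material are converted (percent change of the rate of making product for one percent more partner charged)
- apparent order in free catalyst when 20% of the starting material are converted (percent change of the rate of making product for one percent more free catalyst charged)

**Titration ratio.** That reading pointed me to the added ligand. In the flask, c(free catalyst) as charged stood at 0.700 of c(added ligand) as charged; I called this charged catalyst over charged ligand the titration ratio. For a rate proportional to c(free catalyst), a ligand that binds nothing gives order one. For the same rate with the ligand in excess and binding tightly, each addition of catalyst also removes free ligand, and the order is one over one minus the ratio, here 3.33. The flask's ratio stood higher than summer's 0.533, so I committed to a catalyst order between 1.38 and 3.33. Partner, the limiting reagent, was never varied apart from starting material, so I gave it no number.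

**The forecast.** It gave 1.3 in free catalyst and 0.2 in partner, citing “more catalyst titrating ligand”. Its catalyst order stands below my bracket.

**The result.** At 20% conversion, reached after 14.3 min, the flask gave 1.7 in free catalyst and 0.081 in partner.

    free catalyst + added ligand ⇌ idle complex, settled at all times (K = 4400 M⁻¹)
    catalyst intermediate C → free catalyst + product (k = 3.20 s⁻¹)
    partner + catalyst intermediate B → catalyst intermediate C (k = 1.20 M⁻¹ s⁻¹)
    starting material + free catalyst → catalyst intermediate A (k = 1.00 M⁻¹ s⁻¹)
    catalyst intermediate A → catalyst intermediate B (k = 0.0630 s⁻¹)

**Parking.** Parking free catalyst as idle complex lifted the catalyst order. The same flask without parking, where the ligand binds nothing, gave 1.0, against 1.7 with it. At 6.00 min the flask held 75.7% of its catalyst as idle complex, which at a titration ratio of 0.700 is 53.0% of the ligand charged.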